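**Retrosynthetic overview**
1. The target is read as fisetinidol-(4β→6)-fisetinidol-(4α→6)-mollisacacidin. The last two operations are global hydrogenolysis and NaBH4 reduction of a C4 ketone in the bottom unit; until then that ketone keeps ring A of the bottom unit inert and its C4 unable to ionize.
2. Key disconnection (bottom unit): ring C is opened at O1–C2 to an ortho-hydroxyaryl trans-epoxy ketone. Its ring A (C4a, C5, C6, C7, C8, C8a) is then taken apart by retro-Diels–Alder/aromatization into a 1-methoxy-1,3-bis(silyloxy)diene hanging from C4 of the middle unit and one enantiopure epoxy ynone that carries C5, C4a, C4, C3, C2 and ring B.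
3. The same two reagents build every unit. A flavan-4-yl cation is captured by the γ-carbon of the silyloxydiene (cis to a 3-benzyloxy group for the top 4β bond, trans under 3-O-carbonate participation for the middle 4α bond); the keto ester is turned into the next diene, so each interflavan bond ends at C6 by construction.
4. Ring order: top unit rings A and C (step 5), middle unit rings A and C (step 10), bottom unit ring A and then ring C by O1–C2 closure (step 15).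
5. Enabling feature: ring A of each unit is a benzene with oxygen on C8a (O1) and on C7, the acyl-type carbon C4 on C4a and the interflavan carbon on C6, which is the pattern a 1,1,3-trioxygenated diene gives with an ethynyl ketone. C2 is benzylic to the para-oxygenated ring B, so the phenol O1–H formed in the aromatization opens the C2–C3 epoxide at C2.

Key step: step 15

Remark: 1-methoxy-1,3-bis(trimethylsilyloxy)buta-1,3-diene is taken as a purchasable reagent (otherwise one operation from methyl acetoacetate); target descriptors are C2 R and C3 S in every unit, C4 S (top), R (middle), R (bottom).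

**Route**

Step 1
Reactants: 1 3,4-bis(benzyloxy)benzaldehyde; 2 (triphenylphosphoranylidene)acetaldehyde
Product: 3 (E)-3-[3,4-bis(benzyloxy)phenyl]prop-2-enal
Conditions: toluene, 80 °C
Reagents that add atoms: none
Why: Wittig olefination with the stabilized formylmethylene ylide should give the (E)-enal selectively.

Step 2
Reactants: 3 (E)-3-[3,4-bis(benzyloxy)phenyl]prop-2-enal
Product: 4 (2R,3S)-3-[3,4-bis(benzyloxy)phenyl]oxirane-2-carbaldehyde
Conditions: 35% aq. H2O2 (1.3 equiv), (R)-2-{bis[3,5-bis(trifluoromethyl)phenyl](trimethylsilyloxy)methyl}pyrrolidine (10 mol%), CH2Cl2, 20 °C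
Reagents that add atoms: hydrogen peroxide OO
Why: Iminium–enamine organocatalytic epoxidation of an enal: the peroxide adds to C3 of the (E)-iminium ion on the face away from the diaryl(silyloxy)methyl group (the Re face of C3 with the (R)-catalyst, by a steric-shielding model) and the enamine closes the trans-epoxide on the same face, which sets C2 (R) and C3 (S).

Step 3
Reactants: 4 (2R,3S)-3-[3,4-bis(benzyloxy)phenyl]oxirane-2-carbaldehyde
Product: 5 1-{(2S,3S)-3-[3,4-bis(benzyloxy)phenyl]oxiran-2-yl}prop-2-yn-1-ol (both carbinol epimers)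
Conditions: HC≡CMgBr (1.2 equiv), THF, −78 °C; pH 7 buffer
Reagents that add atoms: ethynylmagnesium bromide C#C[Mg]Br
Why: Chemoselective 1,2-addition of the alkynyl Grignard reagent to the aldehyde at low temperature leaves the epoxide untouched; the new carbinol center is formed as a mixture and is erased in step 4.

Step 4
Reactants: 5 1-{(2S,3S)-3-[3,4-bis(benzyloxy)phenyl]oxiran-2-yl}prop-2-yn-1-ol
Product: 6 1-{(2R,3S)-3-[3,4-bis(benzyloxy)phenyl]oxiran-2-yl}prop-2-yn-1-one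
Conditions: IBX (2-iodoxybenzoic acid, 1.5 equiv), DMSO, 20 °C
Reagents that add atoms: none
Why: Neutral IBX oxidation of a propargylic alcohol to the ynone should leave the acid-sensitive aryl epoxide and the terminal alkyne intact.

Step 5
Reactants: 6 1-{(2R,3S)-3-[3,4-bis(benzyloxy)phenyl]oxiran-2-yl}prop-2-yn-1-one; 7 1-methoxy-1,3-bis(trimethylsilyloxy)buta-1,3-diene
Product: 10 (2R,3R)-2-[3,4-bis(benzyloxy)phenyl]-3,7-dihydroxychroman-4-one (3′,4′-di-O-benzylfustin), via cyclohexadiene cycloadduct 8 (not isolated), via dihydroxyphenyl epoxy ketone 9 (not isolated)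
Conditions: toluene, 25 → 60 °C; then THF–H2O, p-TsOH·H2O (10 mol%), 25 °C
Reagents that add atoms: none
Why: Diels–Alder reaction of the electron-rich diene with the ethynyl ketone (diene C4 to the terminal alkyne carbon) is followed by acid-induced loss of methanol (aromatization of ring A) and desilylation; the phenol ortho to the carbonyl then opens the epoxide 6-endo at the benzylic carbon with inversion (C2 R, C3 R carried over) to give the trans-dihydroflavonol.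

Step 6
Reactants: 10 3′,4′-di-O-benzylfustin
Product: 11 (2R,3S,4R)-2-[3,4-bis(benzyloxy)phenyl]chromane-3,4,7-triol (3′,4′-di-O-benzylmollisacacidin)
Conditions: NaBH4, THF–EtOH, 0 °C
Reagents that add atoms: none
Why: Borohydride reduction of a trans-dihydroflavonol: hydride adds axially to C4, cis to O3, so the 2,3-trans-3,4-trans diol is expected (the C4 configuration is lost again in step 8).

Step 7
Reactants: 11 3′,4′-di-O-benzylmollisacacidin
Product: 12 (2R,3S,4R)-3,4,7-tris(benzyloxy)-2-[3,4-bis(benzyloxy)phenyl]chromane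
Conditions: NaH, BnBr, Bu4NI (cat.), DMF, 0 → 20 °C
Reagents that add atoms: benzyl bromide BrCc1ccccc1
Why: Williamson etherification of the phenol and both alcohols; the 3-benzyloxy group is non-participating and the benzylic 4-benzyloxy group is the leaving group of step 8.

Step 8
Reactants: 12 penta-O-benzylmollisacacidin; 7 1-methoxy-1,3-bis(trimethylsilyloxy)buta-1,3-diene
Product: 14 methyl 4-{(2R,3S,4S)-3,7-bis(benzyloxy)-2-[3,4-bis(benzyloxy)phenyl]chroman-4-yl}-3-oxobutanoate, via silyl enol ether 13 (not isolated)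
Conditions: TMSOTf (0.2 equiv), 7 (2 equiv), CH2Cl2, −78 °C; then 1 M HCl, THF, 0 °C
Reagents that add atoms: none
Why: Vinylogous Mukaiyama-type alkylation: TMSOTf ionizes the 4-benzyloxy group to the flavan-4-yl cation (stabilized by O1 and O7 of ring A), and the small, strongly nucleophilic γ-carbon of the diene outruns the benzyloxyarene rings and adds along the axial trajectory of the half-chair whose 3-benzyloxy group is pseudo-equatorial, that is anti to the axial H3 and cis to O3, which should set C4 (S) with the 3,4-cis (4β) relation.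

Step 9
Reactants: 14 keto ester of step 8
Product: 15 (2R,3S,4S)-3,7-bis(benzyloxy)-2-[3,4-bis(benzyloxy)phenyl]-4-[(1Z)-4-methoxy-2,4-bis(trimethylsilyloxy)buta-1,3-dien-1-yl]chromane
Conditions: TMSOTf (2.4 equiv), Et3N (3 equiv), Et2O, 0 → 20 °C; salt layer removed, used crude
Reagents that add atoms: trimethylsilyl trifluoromethanesulfonate C[Si](C)(C)OS(=O)(=O)C(F)(F)F
Why: Soft enolization silylates the ketone enol and then the vinylogous ester enol to the 1-methoxy-1,3-bis(silyloxy)diene; the more stable (Z)-enol ether, with the flavanyl group trans to the diene chain, is expected to prevail.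

Step 10
Reactants: 15 flavanyl bis(silyloxy)diene; 6 1-{(2R,3S)-3-[3,4-bis(benzyloxy)phenyl]oxiran-2-yl}prop-2-yn-1-one
Product: 18 3,7,3′,4′-tetra-O-benzylfisetinidol-(4β→6)-3′,4′-di-O-benzylfustin, via cyclohexadiene cycloadduct 16 (not isolated), via dihydroxyaryl epoxy ketone 17 (not isolated)
Conditions: toluene, 80 °C; then THF–H2O, p-TsOH·H2O (10 mol%), 25 °C
Reagents that add atoms: none
Why: Same Diels–Alder/aromatization/6-endo epoxide opening as in step 5; the flavanyl-bearing diene terminus becomes C6 of the new ring A, so the 4→6 linkage is fixed by construction, and C2 (R) and C3 (R) of the new unit come from the epoxide as before.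

Step 11
Reactants: 18 dimer ketone
Product: 19 3,7,3′,4′-tetra-O-benzylfisetinidol-(4β→6)-3′,4′-di-O-benzylmollisacacidin
Conditions: NaBH4, THF–EtOH, 0 °C
Reagents that add atoms: none
Why: Borohydride reduction of the trans-dihydroflavonol unit as in step 6 should give the 3,4-trans diol of the lower unit.

Step 12
Reactants: 19 dimer triol
Product: 20 3,7,3′,4′-tetra-O-benzylfisetinidol-(4β→6)-3′,4′-di-O-benzyl-3,4,7-tris-O-(benzyloxycarbonyl)mollisacacidin
Conditions: benzyl chloroformate (6 equiv), pyridine, DMAP (cat.), CH2Cl2, 0 → 20 °C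
Reagents that add atoms: benzyl chloroformate O=C(Cl)OCc1ccccc1
Why: Acylation of the phenol and both secondary alcohols; the 4-O-carbonate is the leaving group and the 3-O-carbonate the participating group of step 13, the 7-O-carbonate tempers the cation, and all three fall to hydrogenolysis.

Step 13
Reactants: 20 dimer tris(carbonate); 7 1-methoxy-1,3-bis(trimethylsilyloxy)buta-1,3-diene
Product: 22 methyl 4-[3,7,3′,4′-tetra-O-benzylfisetinidol-(4β→6)-3′,4′-di-O-benzyl-3,7-bis-O-(benzyloxycarbonyl)fisetinidol-4α-yl]-3-oxobutanoate, via silyl enol ether 21 (not isolated)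
Conditions: TMSOTf (0.3 equiv), 7 (2 equiv), CH2Cl2, −78 → −40 °C; then 1 M HCl, THF, 0 °C
Reagents that add atoms: none
Why: Vinylogous Mukaiyama-type alkylation under neighboring-group control: ionization of the 4-O-carbonate is assisted by the 3-O-carbonate carbonyl (cis-fused dioxolanylium ion across C3–C4) and the γ-carbon of the diene opens it at C4 from the opposite face, which should set C4 (R) with the 3,4-trans (4α) relation.

Step 14
Reactants: 22 dimer keto ester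
Product: 23 (Z)-1-methoxy-1,3-bis(trimethylsilyloxy)buta-1,3-diene carrying the protected dimer of 22 (4α) on its C4
Conditions: TMSOTf (2.4 equiv), Et3N (3 equiv), Et2O, 0 → 20 °C; salt layer removed, used crude
Reagents that add atoms: trimethylsilyl trifluoromethanesulfonate C[Si](C)(C)OS(=O)(=O)C(F)(F)F
Why: Soft enolization/silylation as in step 9; the carbonates have no enolizable hydrogen and should survive.

Step 15
Reactants: 23 dimer bis(silyloxy)diene; 6 1-{(2R,3S)-3-[3,4-bis(benzyloxy)phenyl]oxiran-2-yl}prop-2-yn-1-one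
Product: 26 3,7,3′,4′-tetra-O-benzylfisetinidol-(4β→6)-3′,4′-di-O-benzyl-3,7-bis-O-(benzyloxycarbonyl)fisetinidol-(4α→6)-3′,4′-di-O-benzylfustin, via cyclohexadiene cycloadduct 24 (not isolated), via dihydroxyaryl epoxy ketone 25 (not isolated)
Conditions: toluene, 80 °C; then THF–H2O, p-TsOH·H2O (10 mol%), 25 °C
Reagents that add atoms: none
Why: The silyloxydiene of 23 and the ethynyl ketone of 6 combine in a normal-electron-demand Diels–Alder reaction in which the flavanyl-bearing diene terminus (future C6) bonds to the terminal alkyne carbon (future C5) and the ketene acetal carbon (future C8a) to the acyl-bearing carbon (future C4a), so that cycloadduct 24 already holds all six carbons of ring A of the bottom unit with the interflavan bond fixed at C6. Mild acid then expels methanol from the ketal carbon, which aromatizes ring A, and hydrolyses both silyl ethers to give 25, whose new O1–H group sits ortho to the epoxy ketone. O1 attacks the benzylic epoxide carbon C2 in a 6-endo-tet opening, preferred over 5-exo attack at C3 because the 3,4-bis(benzyloxy)phenyl ring stabilizes positive charge at C2, and this closes ring C through the O1–C2 bond. The closest known reaction types are the Diels–Alder/aromatization of 1-alkoxy-1,3-bis(silyloxy)buta-1,3-dienes with acetylenic carbonyl compounds to 2,4-dihydroxyaryl carbonyl compounds and the acid-mediated cyclization of 2′-hydroxychalcone epoxides to trans-dihydroflavonols. C3 (R) is carried over unchanged from the epoxide of 6 and C2 (R) arises by inversion at the epoxide carbon (an ionic opening would close to the same diequatorial 2,3-trans ring), while the six stereocenters of the two upper units are untouched. The step needs regioselective cycloaddition, secured by the matched polarization of diene and ynone and by the (Z)-enol ether geometry that keeps the flavanyl group outside the s-cis diene, and it needs the new ring A to stay inert afterwards, secured by the C4 carbonyl.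

Step 16
Reactants: 26 protected trimer ketone
Product: 27 fisetinidol-(4β→6)-fisetinidol-(4α→6)-fustin
Conditions: H2 (1 atm), Pd(OH)2/C, THF–MeOH, 20 °C
Reagents that add atoms: none
Why: Neutral hydrogenolysis should cleave the eight benzyl ethers and the two benzyl carbonates (to toluene and CO2), while the aryl ketone, the interflavan C–C bonds and the ring C ether bonds are expected to survive.

Step 17
Reactants: 27 fisetinidol-(4β→6)-fisetinidol-(4α→6)-fustin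
Product: 28 fisetinidol-(4β→6)-fisetinidol-(4α→6)-mollisacacidin (CNP0255184.1)
Conditions: NaBH4 (excess), MeOH, 0 °C, argon; AcOH to pH 6
Reagents that add atoms: none
Why: Borohydride reduction of the free-phenolic trans-dihydroflavonol unit: hydride adds axially to C4, cis to O3, so the equatorial 4-hydroxyl trans to the 3-hydroxyl (C4 R) is expected, as in the reduction of fustin to mollisacacidin.

**Compound list**

1 | 3,4-bis(benzyloxy)benzaldehyde | O=Cc1ccc(OCc2ccccc2)c(OCc2ccccc2)c1 | starting material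
2 | (triphenylphosphoranylidene)acetaldehyde | O=CC=P(c1ccccc1)(c1ccccc1)c1ccccc1 | starting material
3 | (E)-3-[3,4-bis(benzyloxy)phenyl]prop-2-enal | O=C/C=C/c1ccc(OCc2ccccc2)c(OCc2ccccc2)c1 | intermediate
4 | (2R,3S)-3-[3,4-bis(benzyloxy)phenyl]oxirane-2-carbaldehyde | O=C[C@@H]1O[C@H]1c1ccc(OCc2ccccc2)c(OCc2ccccc2)c1 | intermediate
5 | 1-{(2S,3S)-3-[3,4-bis(benzyloxy)phenyl]oxiran-2-yl}prop-2-yn-1-ol (both carbinol epimers) | C#CC(O)[C@@H]1O[C@H]1c1ccc(OCc2ccccc2)c(OCc2ccccc2)c1 | intermediate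
6 | 1-{(2R,3S)-3-[3,4-bis(benzyloxy)phenyl]oxiran-2-yl}prop-2-yn-1-one | C#CC(=O)[C@@H]1O[C@H]1c1ccc(OCc2ccccc2)c(OCc2ccccc2)c1 | intermediate
7 | 1-methoxy-1,3-bis(trimethylsilyloxy)buta-1,3-diene | COC(O[Si](C)(C)C)=CC(=C)O[Si](C)(C)C | starting material
8 | {(2R,3S)-3-[3,4-bis(benzyloxy)phenyl]oxiran-2-yl}[6-methoxy-4,6-bis(trimethylsilyloxy)cyclohexa-1,4-dien-1-yl]methanone (both C6 epimers) | COC1(O[Si](C)(C)C)C=C(O[Si](C)(C)C)CC=C1C(=O)[C@@H]1O[C@H]1c1ccc(OCc2ccccc2)c(OCc2ccccc2)c1 | intermediate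
9 | (2,4-dihydroxyphenyl){(2R,3S)-3-[3,4-bis(benzyloxy)phenyl]oxiran-2-yl}methanone | O=C(c1ccc(O)cc1O)[C@@H]1O[C@H]1c1ccc(OCc2ccccc2)c(OCc2ccccc2)c1 | intermediate
10 | (2R,3R)-2-[3,4-bis(benzyloxy)phenyl]-3,7-dihydroxychroman-4-one (3′,4′-di-O-benzylfustin) | Oc1ccc2c(c1)O[C@H](c1ccc(OCc3ccccc3)c(OCc3ccccc3)c1)[C@@H](O)C2=O | intermediate
11 | (2R,3S,4R)-2-[3,4-bis(benzyloxy)phenyl]chromane-3,4,7-triol (3′,4′-di-O-benzylmollisacacidin) | Oc1ccc2c(c1)O[C@H](c1ccc(OCc3ccccc3)c(OCc3ccccc3)c1)[C@@H](O)[C@@H]2O | intermediate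
12 | (2R,3S,4R)-3,4,7-tris(benzyloxy)-2-[3,4-bis(benzyloxy)phenyl]chromane | C(c3ccccc3)Oc1ccc2c(c1)O[C@H](c1ccc(OCc3ccccc3)c(OCc3ccccc3)c1)[C@@H](OCc1ccccc1)[C@@H]2OCc1ccccc1 | intermediate
13 | methyl 4-{(2R,3S,4S)-3,7-bis(benzyloxy)-2-[3,4-bis(benzyloxy)phenyl]chroman-4-yl}-3-(trimethylsilyloxy)but-2-enoate (alkene geometry open) | C(c3ccccc3)Oc1ccc2c(c1)O[C@H](c1ccc(OCc3ccccc3)c(OCc3ccccc3)c1)[C@@H](OCc1ccccc1)[C@H]2CC(O[Si](C)(C)C)=CC(=O)OC | intermediate
14 | methyl 4-{(2R,3S,4S)-3,7-bis(benzyloxy)-2-[3,4-bis(benzyloxy)phenyl]chroman-4-yl}-3-oxobutanoate | C(c3ccccc3)Oc1ccc2c(c1)O[C@H](c1ccc(OCc3ccccc3)c(OCc3ccccc3)c1)[C@@H](OCc1ccccc1)[C@H]2CC(=O)CC(=O)OC | intermediate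
15 | (2R,3S,4S)-3,7-bis(benzyloxy)-2-[3,4-bis(benzyloxy)phenyl]-4-[(1Z)-4-methoxy-2,4-bis(trimethylsilyloxy)buta-1,3-dien-1-yl]chromane | C(c3ccccc3)Oc1ccc2c(c1)O[C@H](c1ccc(OCc3ccccc3)c(OCc3ccccc3)c1)[C@@H](OCc1ccccc1)[C@H]2/C=C(O[Si](C)(C)C)/C=C(OC)O[Si](C)(C)C | intermediate
16 | Diels–Alder adduct of 15 and 6: [3-(3,7,3′,4′-tetra-O-benzylfisetinidol-4β-yl)-6-methoxy-4,6-bis(trimethylsilyloxy)cyclohexa-1,4-dien-1-yl]{(2R,3S)-3-[3,4-bis(benzyloxy)phenyl]oxiran-2-yl}methanone (epimers at C3 and C6 of the cyclohexadiene) | C(c3ccccc3)Oc1ccc2c(c1)O[C@H](c1ccc(OCc3ccccc3)c(OCc3ccccc3)c1)[C@@H](OCc1ccccc1)[C@H]2C1C=C(C(=O)[C@@H]2O[C@H]2c2ccc(OCc3ccccc3)c(OCc3ccccc3)c2)C(OC)(O[Si](C)(C)C)C=C1O[Si](C)(C)C | intermediate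
17 | [2,4-dihydroxy-5-(3,7,3′,4′-tetra-O-benzylfisetinidol-4β-yl)phenyl]{(2R,3S)-3-[3,4-bis(benzyloxy)phenyl]oxiran-2-yl}methanone | C(c3ccccc3)Oc1ccc2c(c1)O[C@H](c1ccc(OCc3ccccc3)c(OCc3ccccc3)c1)[C@@H](OCc1ccccc1)[C@H]2c1cc(C(=O)[C@@H]2O[C@H]2c2ccc(OCc3ccccc3)c(OCc3ccccc3)c2)c(O)cc1O | intermediate
18 | 3,7,3′,4′-tetra-O-benzylfisetinidol-(4β→6)-3′,4′-di-O-benzylfustin | C(c3ccccc3)Oc1ccc2c(c1)O[C@H](c1ccc(OCc3ccccc3)c(OCc3ccccc3)c1)[C@@H](OCc1ccccc1)[C@H]2c1cc2c(cc1O)O[C@H](c1ccc(OCc3ccccc3)c(OCc3ccccc3)c1)[C@@H](O)C2=O | intermediate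
19 | 3,7,3′,4′-tetra-O-benzylfisetinidol-(4β→6)-3′,4′-di-O-benzylmollisacacidin | C(c3ccccc3)Oc1ccc2c(c1)O[C@H](c1ccc(OCc3ccccc3)c(OCc3ccccc3)c1)[C@@H](OCc1ccccc1)[C@H]2c1cc2c(cc1O)O[C@H](c1ccc(OCc3ccccc3)c(OCc3ccccc3)c1)[C@@H](O)[C@@H]2O | intermediate
20 | 3,7,3′,4′-tetra-O-benzylfisetinidol-(4β→6)-3′,4′-di-O-benzyl-3,4,7-tris-O-(benzyloxycarbonyl)mollisacacidin | C(c3ccccc3)Oc1ccc2c(c1)O[C@H](c1ccc(OCc3ccccc3)c(OCc3ccccc3)c1)[C@@H](OCc1ccccc1)[C@H]2c1cc2c(cc1OC(=O)OCc3ccccc3)O[C@H](c1ccc(OCc3ccccc3)c(OCc3ccccc3)c1)[C@@H](OC(=O)OCc1ccccc1)[C@@H]2OC(=O)OCc1ccccc1 | intermediate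
21 | methyl 4-[3,7,3′,4′-tetra-O-benzylfisetinidol-(4β→6)-3′,4′-di-O-benzyl-3,7-bis-O-(benzyloxycarbonyl)fisetinidol-4α-yl]-3-(trimethylsilyloxy)but-2-enoate (alkene geometry open) | C(c3ccccc3)Oc1ccc2c(c1)O[C@H](c1ccc(OCc3ccccc3)c(OCc3ccccc3)c1)[C@@H](OCc1ccccc1)[C@H]2c1cc2c(cc1OC(=O)OCc3ccccc3)O[C@H](c1ccc(OCc3ccccc3)c(OCc3ccccc3)c1)[C@@H](OC(=O)OCc1ccccc1)[C@@H]2CC(O[Si](C)(C)C)=CC(=O)OC | intermediate
22 | methyl 4-[3,7,3′,4′-tetra-O-benzylfisetinidol-(4β→6)-3′,4′-di-O-benzyl-3,7-bis-O-(benzyloxycarbonyl)fisetinidol-4α-yl]-3-oxobutanoate | C(c3ccccc3)Oc1ccc2c(c1)O[C@H](c1ccc(OCc3ccccc3)c(OCc3ccccc3)c1)[C@@H](OCc1ccccc1)[C@H]2c1cc2c(cc1OC(=O)OCc3ccccc3)O[C@H](c1ccc(OCc3ccccc3)c(OCc3ccccc3)c1)[C@@H](OC(=O)OCc1ccccc1)[C@@H]2CC(=O)CC(=O)OC | intermediate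
23 | (1Z)-4-methoxy-2,4-bis(trimethylsilyloxy)buta-1,3-dien-1-yl derivative at C4 (4α) of the protected dimer of 22 | C(c3ccccc3)Oc1ccc2c(c1)O[C@H](c1ccc(OCc3ccccc3)c(OCc3ccccc3)c1)[C@@H](OCc1ccccc1)[C@H]2c1cc2c(cc1OC(=O)OCc3ccccc3)O[C@H](c1ccc(OCc3ccccc3)c(OCc3ccccc3)c1)[C@@H](OC(=O)OCc1ccccc1)[C@@H]2/C=C(O[Si](C)(C)C)/C=C(OC)O[Si](C)(C)C | intermediate
24 | Diels–Alder adduct of 23 and 6: 6-methoxy-4,6-bis(trimethylsilyloxy)cyclohexa-1,4-dien-1-yl (2R,3S)-3-[3,4-bis(benzyloxy)phenyl]oxiran-2-yl ketone carrying the protected dimer (4α) on C3 of the cyclohexadiene (epimers at C3 and C6) | C(c3ccccc3)Oc1ccc2c(c1)O[C@H](c1ccc(OCc3ccccc3)c(OCc3ccccc3)c1)[C@@H](OCc1ccccc1)[C@H]2c1cc2c(cc1OC(=O)OCc3ccccc3)O[C@H](c1ccc(OCc3ccccc3)c(OCc3ccccc3)c1)[C@@H](OC(=O)OCc1ccccc1)[C@@H]2C1C=C(C(=O)[C@@H]2O[C@H]2c2ccc(OCc3ccccc3)c(OCc3ccccc3)c2)C(OC)(O[Si](C)(C)C)C=C1O[Si](C)(C)C | intermediate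
25 | 2,4-dihydroxyphenyl (2R,3S)-3-[3,4-bis(benzyloxy)phenyl]oxiran-2-yl ketone carrying the protected dimer (4α) on C5 of the dihydroxyphenyl ring | C(c3ccccc3)Oc1ccc2c(c1)O[C@H](c1ccc(OCc3ccccc3)c(OCc3ccccc3)c1)[C@@H](OCc1ccccc1)[C@H]2c1cc2c(cc1OC(=O)OCc3ccccc3)O[C@H](c1ccc(OCc3ccccc3)c(OCc3ccccc3)c1)[C@@H](OC(=O)OCc1ccccc1)[C@@H]2c1cc(C(=O)[C@@H]2O[C@H]2c2ccc(OCc3ccccc3)c(OCc3ccccc3)c2)c(O)cc1O | intermediate
26 | 3,7,3′,4′-tetra-O-benzylfisetinidol-(4β→6)-3′,4′-di-O-benzyl-3,7-bis-O-(benzyloxycarbonyl)fisetinidol-(4α→6)-3′,4′-di-O-benzylfustin | C(c3ccccc3)Oc1ccc2c(c1)O[C@H](c1ccc(OCc3ccccc3)c(OCc3ccccc3)c1)[C@@H](OCc1ccccc1)[C@H]2c1cc2c(cc1OC(=O)OCc3ccccc3)O[C@H](c1ccc(OCc3ccccc3)c(OCc3ccccc3)c1)[C@@H](OC(=O)OCc1ccccc1)[C@@H]2c1cc2c(cc1O)O[C@H](c1ccc(OCc3ccccc3)c(OCc3ccccc3)c1)[C@@H](O)C2=O | intermediate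
27 | fisetinidol-(4β→6)-fisetinidol-(4α→6)-fustin | Oc1ccc2c(c1)O[C@H](c1ccc(O)c(O)c1)[C@@H](O)[C@H]2c1cc2c(cc1O)O[C@H](c1ccc(O)c(O)c1)[C@@H](O)[C@@H]2c1cc2c(cc1O)O[C@H](c1ccc(O)c(O)c1)[C@@H](O)C2=O | intermediate
28 | fisetinidol-(4β→6)-fisetinidol-(4α→6)-mollisacacidin (CNP0255184.1) | Oc1ccc2c(c1)O[C@H](c1ccc(O)c(O)c1)[C@@H](O)[C@H]2c1cc2c(cc1O)O[C@H](c1ccc(O)c(O)c1)[C@@H](O)[C@@H]2c1cc2c(cc1O)O[C@H](c1ccc(O)c(O)c1)[C@@H](O)[C@@H]2O | target

**Summary**

Total step count: 17. Longest linear sequence: 17 steps (1 → 28); compounds 6 and 7 are each used three times.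

Steps most likely to fail:

Step 15. The cycloaddition may be slow because the γ-branched diene terminus is crowded and the s-cis diene is thinly populated, so that hydrolytic loss of the silyl enol ethers takes over. The fallback attaches a ready-made ring A by Friedel–Crafts alkylation and builds ring C by the chalcone epoxide route; it sets out from 19 and comes back at 27. Exhaustive benzylation of 19 (NaH, BnBr, DMF) should give the perbenzylated dimer F1. TMSOTf (CH2Cl2, −40 °C) with an excess of commercial 1-[4-(benzyloxy)-2-hydroxyphenyl]ethanone should alkylate that arene para to its free hydroxyl group, the bulky arene approaching C4 anti to the 3-benzyloxy group, to give the flavanyl acetophenone F2. MOMCl/iPr2NEt should give the methoxymethyl ether F3, and Claisen–Schmidt condensation with 1 (KOH, EtOH–THF) the chalcone F4. Juliá–Colonna epoxidation (poly-L-leucine, urea–H2O2, DBU, THF) should give the (αR,βS)-epoxide F5. HCl in MeOH–THF (45 °C) removes the MOM group and closes ring C to the perbenzylated trimer ketone F6, and hydrogenolysis (H2, Pd(OH)2/C) then gives 27.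

Step 8. Facial discrimination in the capture of the flavan-4-yl cation may be insufficient, with attack anti to the 3-benzyloxy group leading to the 4α epimer. The fallback delivers the carbon nucleophile from O3 through a temporary silicon tether; it sets out from 11 and comes back at 14. Benzylation of the phenol of 11 (BnBr, K2CO3, acetone) should give the 7-O-benzyl diol F7, and allyl(chloro)dimethylsilane/imidazole the bis(allyldimethylsilyl) ether F8. BF3·OEt2 (CH2Cl2, −78 °C) ionizes C4 and the allyl group of the 3-O-silyl ether is transferred through a seven-membered SE2′ transition state, which is possible only on the face of O3; K2CO3/MeOH then frees the 4β-allyl alcohol F9. NaH/BnBr gives the benzyl ether F10, Lemieux–Johnson cleavage (OsO4 cat., NaIO4, 2,6-lutidine, dioxane–H2O) the aldehyde F11, and Roskamp homologation (methyl diazoacetate, SnCl2 cat., CH2Cl2) gives 14.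

Step 13. The bridged dioxolanylium ion may lose its benzyl group and collapse to a 3,4-cyclic carbonate, or the open cation may be captured on the wrong face. The fallback replaces participation by anti opening of a 3,4-epoxide; it sets out from 19 and comes back at 22. Phenol-selective acylation of 19 (benzyl chloroformate 1.05 equiv, Et3N, CH2Cl2, −20 °C) should give the 7-O-carbonate diol F12. Mitsunobu cyclodehydration (PPh3, DIAD, THF), in which the benzylic 4-hydroxyl is activated and displaced by O3 with inversion, should give the 3,4-epoxide F13 with its oxygen trans to the C2 aryl group. BF3·OEt2 (CH2Cl2, −78 °C) and diene 7 open it anti at the benzylic C4, and acidic work-up gives the 3-hydroxy keto ester F14 (3,4-trans). Benzyl chloroformate/pyridine/DMAP then returns 22.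

**Further compounds**

F1 | step 15 | 3,7,3′,4′-tetra-O-benzylfisetinidol-(4β→6)-3,4,7,3′,4′-penta-O-benzylmollisacacidin | C(c3ccccc3)Oc1ccc2c(c1)O[C@H](c1ccc(OCc3ccccc3)c(OCc3ccccc3)c1)[C@@H](OCc1ccccc1)[C@H]2c1cc2c(cc1OCc3ccccc3)O[C@H](c1ccc(OCc3ccccc3)c(OCc3ccccc3)c1)[C@@H](OCc1ccccc1)[C@@H]2OCc1ccccc1
F2 | step 15 | 1-[4-(benzyloxy)-2-hydroxy-5-(perbenzylated fisetinidol-(4β→6)-fisetinidol-4α-yl)phenyl]ethanone | C(c3ccccc3)Oc1ccc2c(c1)O[C@H](c1ccc(OCc3ccccc3)c(OCc3ccccc3)c1)[C@@H](OCc1ccccc1)[C@H]2c1cc2c(cc1OCc3ccccc3)O[C@H](c1ccc(OCc3ccccc3)c(OCc3ccccc3)c1)[C@@H](OCc1ccccc1)[C@@H]2c1cc(C(C)=O)c(O)cc1OCc3ccccc3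
F3 | step 15 | 2-O-methoxymethyl ether of F2 | C(c3ccccc3)Oc1ccc2c(c1)O[C@H](c1ccc(OCc3ccccc3)c(OCc3ccccc3)c1)[C@@H](OCc1ccccc1)[C@H]2c1cc2c(cc1OCc3ccccc3)O[C@H](c1ccc(OCc3ccccc3)c(OCc3ccccc3)c1)[C@@H](OCc1ccccc1)[C@@H]2c1cc(C(C)=O)c(OCOC)cc1OCc3ccccc3
F4 | step 15 | (E)-chalcone from F3 and 1 | C(c3ccccc3)Oc1ccc2c(c1)O[C@H](c1ccc(OCc3ccccc3)c(OCc3ccccc3)c1)[C@@H](OCc1ccccc1)[C@H]2c1cc2c(cc1OCc3ccccc3)O[C@H](c1ccc(OCc3ccccc3)c(OCc3ccccc3)c1)[C@@H](OCc1ccccc1)[C@@H]2c1cc(C(=O)/C=C/c2ccc(OCc3ccccc3)c(OCc3ccccc3)c2)c(OCOC)cc1OCc3ccccc3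
F5 | step 15 | (αR,βS)-epoxide of chalcone F4 | C(c3ccccc3)Oc1ccc2c(c1)O[C@H](c1ccc(OCc3ccccc3)c(OCc3ccccc3)c1)[C@@H](OCc1ccccc1)[C@H]2c1cc2c(cc1OCc3ccccc3)O[C@H](c1ccc(OCc3ccccc3)c(OCc3ccccc3)c1)[C@@H](OCc1ccccc1)[C@@H]2c1cc(C(=O)[C@@H]2O[C@H]2c2ccc(OCc3ccccc3)c(OCc3ccccc3)c2)c(OCOC)cc1OCc3ccccc3
F6 | step 15 | 3,7,3′,4′-tetra-O-benzylfisetinidol-(4β→6)-3,7,3′,4′-tetra-O-benzylfisetinidol-(4α→6)-7,3′,4′-tri-O-benzylfustin | C(c3ccccc3)Oc1ccc2c(c1)O[C@H](c1ccc(OCc3ccccc3)c(OCc3ccccc3)c1)[C@@H](OCc1ccccc1)[C@H]2c1cc2c(cc1OCc3ccccc3)O[C@H](c1ccc(OCc3ccccc3)c(OCc3ccccc3)c1)[C@@H](OCc1ccccc1)[C@@H]2c1cc2c(cc1OCc3ccccc3)O[C@H](c1ccc(OCc3ccccc3)c(OCc3ccccc3)c1)[C@@H](O)C2=O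
F7 | step 8 | (2R,3S,4R)-7-(benzyloxy)-2-[3,4-bis(benzyloxy)phenyl]chromane-3,4-diol | C(c3ccccc3)Oc1ccc2c(c1)O[C@H](c1ccc(OCc3ccccc3)c(OCc3ccccc3)c1)[C@@H](O)[C@@H]2O
F8 | step 8 | 3,4-bis-O-[allyl(dimethyl)silyl] ether of F7 | C(c3ccccc3)Oc1ccc2c(c1)O[C@H](c1ccc(OCc3ccccc3)c(OCc3ccccc3)c1)[C@@H](O[Si](C)(C)CC=C)[C@@H]2O[Si](C)(C)CC=C
F9 | step 8 | (2R,3S,4S)-4-allyl-7-(benzyloxy)-2-[3,4-bis(benzyloxy)phenyl]chroman-3-ol (3,4-cis) | C(c3ccccc3)Oc1ccc2c(c1)O[C@H](c1ccc(OCc3ccccc3)c(OCc3ccccc3)c1)[C@@H](O)[C@H]2CC=C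
F10 | step 8 | (2R,3S,4S)-4-allyl-3,7-bis(benzyloxy)-2-[3,4-bis(benzyloxy)phenyl]chromane | C(c3ccccc3)Oc1ccc2c(c1)O[C@H](c1ccc(OCc3ccccc3)c(OCc3ccccc3)c1)[C@@H](OCc1ccccc1)[C@H]2CC=C
F11 | step 8 | 2-{(2R,3S,4S)-3,7-bis(benzyloxy)-2-[3,4-bis(benzyloxy)phenyl]chroman-4-yl}acetaldehyde | C(c3ccccc3)Oc1ccc2c(c1)O[C@H](c1ccc(OCc3ccccc3)c(OCc3ccccc3)c1)[C@@H](OCc1ccccc1)[C@H]2CC=O
F12 | step 13 | 3,7,3′,4′-tetra-O-benzylfisetinidol-(4β→6)-3′,4′-di-O-benzyl-7-O-(benzyloxycarbonyl)mollisacacidin | C(c3ccccc3)Oc1ccc2c(c1)O[C@H](c1ccc(OCc3ccccc3)c(OCc3ccccc3)c1)[C@@H](OCc1ccccc1)[C@H]2c1cc2c(cc1OC(=O)OCc3ccccc3)O[C@H](c1ccc(OCc3ccccc3)c(OCc3ccccc3)c1)[C@@H](O)[C@@H]2O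
F13 | step 13 | 3,4-epoxide of the lower flavan unit of F12 (epoxide oxygen trans to the C2 aryl group) | C(c3ccccc3)Oc1ccc2c(c1)O[C@H](c1ccc(OCc3ccccc3)c(OCc3ccccc3)c1)[C@@H](OCc1ccccc1)[C@H]2c1cc2c(cc1OC(=O)OCc3ccccc3)O[C@H](c1ccc(OCc3ccccc3)c(OCc3ccccc3)c1)[C@H]3O[C@H]32
F14 | step 13 | methyl 4-[3,7,3′,4′-tetra-O-benzylfisetinidol-(4β→6)-3′,4′-di-O-benzyl-7-O-(benzyloxycarbonyl)fisetinidol-4α-yl]-3-oxobutanoate (free 3-hydroxyl) | C(c3ccccc3)Oc1ccc2c(c1)O[C@H](c1ccc(OCc3ccccc3)c(OCc3ccccc3)c1)[C@@H](OCc1ccccc1)[C@H]2c1cc2c(cc1OC(=O)OCc3ccccc3)O[C@H](c1ccc(OCc3ccccc3)c(OCc3ccccc3)c1)[C@@H](O)[C@@H]2CC(=O)CC(=O)OC
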